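**Plan**

1. Retrosynthetic cuts: first the two ester C–O bonds at C3 and C5, both to (E)-3-methylpent-2-enoic acid, the C5–O cut leading back to a C4–C5 epoxide. Then the ring bond C4–C5, as the olefin C4=C5 of a cyclohexa-1,4-diene; then C1=C2 (Wittig); then the C–allyl bond of the ylide.
2. Structural feature used: in the cyclohexene ring, C4 carries a free OH and C5 an ester trans to it. This is the pattern left by anti opening of a C4–C5 epoxide with a carboxylic acid, so the C4–C5 bond can be made as an olefin. With C1=C2 in place the ring is then a skipped diene, closed by ring-closing metathesis between the vinyl group on C3 and the allyl group on C1, which the E enoate C1=C2 holds on the same side.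
3. Forward order: the allylated ylide and (S)-2-silyloxybut-3-enal are joined at C1=C2, and the only ring is closed at C4–C5. Desilylation, directed epoxidation, esterification of O3 and opening of the epoxide at C5 by the same acid then give the target.
4. Stereochemistry: C3 comes from (S)-but-3-ene-1,2-diol (chiral pool). C4 is set by hydroxyl-directed epoxidation cis to O3. C5 is set by inversion in the anti epoxide opening, which also leaves the 4-OH free. Both acyl groups come from the E acid.

Key step: step 5

Assumption: (E)-3-methylpent-2-enoic acid and (S)-but-3-ene-1,2-diol are taken as purchasable single isomers; locants C1–C6 are those of the cyclohexene ring of the target (C1 bears CO2Me, C3 and C5 the esters, C4 the free OH).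

**Route**

Step 1
Reactants: 1 methyl (triphenylphosphoranylidene)acetate; 2 allyl bromide (3-bromoprop-1-ene)
Product: 4 methyl 2-(triphenylphosphoranylidene)pent-4-enoate, via phosphonium bromide 3 (not isolated)
Conditions: CHCl3, reflux; then 2 M aq. NaOH, CH2Cl2, rt
Reagents that add atoms: none
Why: C-alkylation of the stabilised ylide by the reactive allylic bromide should give phosphonium salt 3, whose acidic α-hydrogen is removed by NaOH to give the α-allyl stabilised ylide (ylide alkylation followed by deprotonation), and no stereocenter is involved.

Step 2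
Reactants: 5 (2S)-but-3-ene-1,2-diol
Product: 6 (3S)-3,4-bis(triethylsilyloxy)but-1-ene
Conditions: Et3SiCl (2.3 equiv), imidazole (3 equiv), CH2Cl2, 0 °C to rt
Reagents that add atoms: chlorotriethylsilane, CC[Si](Cl)(CC)CC
Why: Silyl ether formation at both hydroxyl groups with a silyl chloride and imidazole should be unexceptional and does not touch the stereocenter taken from the chiral pool.

Step 3
Reactants: 6 (3S)-3,4-bis(triethylsilyloxy)but-1-ene
Product: 8 (2S)-2-(triethylsilyloxy)but-3-enal, via alkoxysulfonium chloride 7 (not isolated)
Conditions: (COCl)2, DMSO, CH2Cl2, −78 to −40 °C; then Et3N, −78 to 0 °C; crude 8 used at once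
Reagents that add atoms: none
Why: In this direct Swern oxidation of a primary silyl ether the chlorodimethylsulfonium salt should cleave the unhindered primary triethylsilyl ether to alkoxysulfonium salt 7 while the secondary silyl ether survives, and base then gives the aldehyde, whose α-stereocenter is kept by low temperature and immediate use.

Step 4
Reactants: 8 (2S)-2-(triethylsilyloxy)but-3-enal; 4 methyl 2-(triphenylphosphoranylidene)pent-4-enoate
Product: 9 methyl (2E,4S)-2-(prop-2-enyl)-4-(triethylsilyloxy)hexa-2,5-dienoate
Conditions: CH2Cl2, rt
Reagents that add atoms: none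
Why: The Wittig reaction of a stabilised α-substituted ylide should give the E trisubstituted enoate, with the ester trans to the C3 arm and the allyl group therefore cis to it, under neutral salt-free conditions that should not epimerise the α-silyloxy aldehyde.

Step 5
Reactants: 9 methyl (2E,4S)-2-(prop-2-enyl)-4-(triethylsilyloxy)hexa-2,5-dienoate
Product: 10 methyl (3S)-3-(triethylsilyloxy)cyclohexa-1,4-diene-1-carboxylate
Conditions: second-generation Grubbs catalyst (H2IMes)(PCy3)Cl2Ru=CHPh (3 mol %), 1,4-benzoquinone (10 mol %), CH2Cl2 (0.01 M), 40 °C
Reagents that add atoms: none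
Why: The ruthenium alkylidene should load on the unhindered allyl terminus of 9, add across the vinyl group on C3 in a [2+2] step to a ruthenacyclobutane and cyclorevert, which releases ethene and joins the two former alkene carbons as C4 and C5 of the ring. The closest known reaction type is ring-closing metathesis of 1,6-dienes to cyclohexenes and cyclohexa-1,4-dienes. The six-membered carbocycle is closed by olefin metathesis between two terminal alkenes, with the new cis C4=C5 bond inside the ring, and closure is possible because the E enoate C1=C2 holds the C3 arm and the allyl arm on the same side. No stereocenter is formed: the C3 center is carried through unchanged, and the new C4=C5 olefin is the handle from which C4 and C5 are set in steps 7 and 9. The step needs chemoselectivity for the two terminal alkenes over the electron-poor trisubstituted C1=C2 bond, which should be inert to the catalyst, and it needs the skipped diene to survive, which the silyl ether on O3 (no free doubly allylic alcohol open to redox isomerisation) and the benzoquinone hydride scavenger should secure.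

Step 6
Reactants: 10 methyl (3S)-3-(triethylsilyloxy)cyclohexa-1,4-diene-1-carboxylate
Product: 11 methyl (3S)-3-hydroxycyclohexa-1,4-diene-1-carboxylate
Conditions: HF·pyridine, pyridine, THF, 0 °C; used without storage
Reagents that add atoms: none
Why: Fluoride cleavage of the triethylsilyl ether (desilylation) under pyridine-buffered conditions should release the doubly allylic alcohol without acid- or base-induced loss of water, and the stereocenter is not touched.

Step 7
Reactants: 11 methyl (3S)-3-hydroxycyclohexa-1,4-diene-1-carboxylate
Product: 12 methyl (3R,4R,5S)-4,5-epoxy-3-hydroxycyclohex-1-ene-1-carboxylate (epoxide oxygen on the face of the 3-OH)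
Conditions: mCPBA (1.1 equiv), CH2Cl2, 0 °C; aq. Na2S2O3/NaHCO3 work-up
Reagents that add atoms: 3-chloroperoxybenzoic acid (mCPBA), OOC(=O)c1cccc(Cl)c1
Why: In this hydroxyl-directed Prilezhaev epoxidation the peracid is hydrogen-bonded to the allylic 3-OH and should deliver oxygen to the C4=C5 bond on the face of that hydroxyl group, which sets the C4–O bond cis to O3, while the electron-poor C1=C2 bond should not react.

Step 8
Reactants: 12 methyl (3R,4R,5S)-4,5-epoxy-3-hydroxycyclohex-1-ene-1-carboxylate; 13 (2E)-3-methylpent-2-enoic acid
Product: 14 methyl (3R,4S,5S)-4,5-epoxy-3-{[(2E)-3-methylpent-2-enoyl]oxy}cyclohex-1-ene-1-carboxylate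
Conditions: DCC (1.2 equiv), DMAP (10 mol %), CH2Cl2, 0 °C to rt
Reagents that add atoms: none
Why: Carbodiimide activation with DMAP catalysis (Steglich esterification) should acylate the only free hydroxyl group with retention at C3, under conditions mild enough to leave the epoxide and the E geometry of the acyl group intact.

Step 9
Reactants: 14 methyl (3R,4S,5S)-4,5-epoxy-3-{[(2E)-3-methylpent-2-enoyl]oxy}cyclohex-1-ene-1-carboxylate; 13 (2E)-3-methylpent-2-enoic acid
Product: 15 methyl (3R,4S,5R)-4-hydroxy-3,5-bis{[(2E)-3-methylpent-2-enoyl]oxy}cyclohex-1-ene-1-carboxylate (CNP0268575.1)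
Conditions: 13 (2 equiv), [N,N'-bis(3,5-di-tert-butylsalicylidene)ethane-1,2-diaminato]cobalt (5 mol %; divalent cobalt, oxidised in the flask by air and 13 to the trivalent cobalt carboxylate), i-Pr2NEt (1 equiv), t-BuOMe, air, rt
Reagents that add atoms: none
Why: In this carboxylic acid ring opening of an epoxide under cooperative Lewis acid catalysis, the cobalt-bound carboxylate should attack the cobalt-activated epoxide in an SN2, trans-diaxial fashion at C5, the carbon remote from the electron-withdrawing 3-acyloxy group (analogous 3-alkoxy-4,5-epoxycyclohexenecarboxylates are known to open at C5), which inverts C5 and leaves the C4–O bond untouched, so that the free 4-OH ends cis to O3 and trans to the new ester.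

**Compound list**

1 | methyl (triphenylphosphoranylidene)acetate | COC(=O)C=P(c1ccccc1)(c1ccccc1)c1ccccc1 | starting material
2 | allyl bromide (3-bromoprop-1-ene) | C=CCBr | starting material
3 | [1-(methoxycarbonyl)but-3-enyl]triphenylphosphonium bromide (racemic, not isolated) | COC(=O)C(CC=C)[P+](c1ccccc1)(c1ccccc1)c1ccccc1.[Br-] | intermediate
4 | methyl 2-(triphenylphosphoranylidene)pent-4-enoate | COC(=O)C(CC=C)=P(c1ccccc1)(c1ccccc1)c1ccccc1 | intermediate
5 | (2S)-but-3-ene-1,2-diol | OC[C@@H](O)C=C | starting material
6 | (3S)-3,4-bis(triethylsilyloxy)but-1-ene | CC[Si](CC)(CC)OC[C@@H](O[Si](CC)(CC)CC)C=C | intermediate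
7 | dimethyl{[(2S)-2-(triethylsilyloxy)but-3-enyl]oxy}sulfonium chloride (not isolated) | C[S+](C)OC[C@@H](O[Si](CC)(CC)CC)C=C.[Cl-] | intermediate
8 | (2S)-2-(triethylsilyloxy)but-3-enal | O=C[C@@H](O[Si](CC)(CC)CC)C=C | intermediate
9 | methyl (2E,4S)-2-(prop-2-enyl)-4-(triethylsilyloxy)hexa-2,5-dienoate | COC(=O)/C(CC=C)=C/[C@@H](O[Si](CC)(CC)CC)C=C | intermediate
10 | methyl (3S)-3-(triethylsilyloxy)cyclohexa-1,4-diene-1-carboxylate | COC(=O)C1=C[C@@H](O[Si](CC)(CC)CC)C=CC1 | intermediate
11 | methyl (3S)-3-hydroxycyclohexa-1,4-diene-1-carboxylate | COC(=O)C1=C[C@@H](O)C=CC1 | intermediate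
12 | methyl (3R,4R,5S)-4,5-epoxy-3-hydroxycyclohex-1-ene-1-carboxylate (epoxide cis to OH) | O[C@@H]1C=C(C(=O)OC)C[C@@H]2O[C@H]12 | intermediate
13 | (2E)-3-methylpent-2-enoic acid | CC/C(C)=C/C(=O)O | starting material
14 | methyl (3R,4S,5S)-4,5-epoxy-3-{[(2E)-3-methylpent-2-enoyl]oxy}cyclohex-1-ene-1-carboxylate | CC/C(C)=C/C(=O)O[C@@H]1C=C(C(=O)OC)C[C@@H]2O[C@H]12 | intermediate
15 | methyl (3R,4S,5R)-4-hydroxy-3,5-bis{[(2E)-3-methylpent-2-enoyl]oxy}cyclohex-1-ene-1-carboxylate | CC/C(C)=C/C(=O)O[C@@H]1C=C(C(=O)OC)C[C@@H](OC(=O)/C=C(\C)CC)[C@@H]1O | target

**Step count and risks**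

Total: 9 steps. Longest linear sequence: 8 steps (steps 2 to 9, from diol 5); step 1 is the side branch to ylide 4.

Steps most likely to fail:

Step 9. The epoxide opening may be sluggish, the carboxylate may attack C4 as well as C5, and an acyl group may migrate to the freed 4-OH. The fallback reverses the order of the last two steps; it sets out from 12 and comes back at 15. Epoxy alcohol 12 would be opened with acid 13 under Ti(OiPr)4 mediation (CH2Cl2, rt), where the titanium alkoxide of the 3-OH holds the cis epoxide oxygen and the carboxylate is delivered anti to the remote carbon C5, to give methyl 5-O-[(2E)-3-methylpent-2-enoyl]shikimate F1. The allylic 3-OH of F1, which is less hindered than the 4-OH flanked on both sides, would then be esterified selectively with 13 (DCC, DMAP, CH2Cl2, −20 °C) to give 15.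

Step 7. The peracid may deliver oxygen to the face remote from the hydroxyl group, or the unprotected dienol of step 6 may aromatise by loss of water before it is epoxidised.

Step 5. Olefin migration by ruthenium hydrides, followed by aromatisation through loss of the silyloxy group, may compete with ring closure. The fallback closes the ring before the C1=C2 bond exists; it sets out from 8 and comes back at 10. Aldol addition of the lithium enolate of methyl pent-4-enoate (LiN(i-Pr)2, THF, −78 °C) to aldehyde 8 would give methyl (4S)-3-hydroxy-2-(prop-2-enyl)-4-(triethylsilyloxy)hex-5-enoate F2, as a mixture at C2 and C3 that does not matter. Ring-closing metathesis of this 1,7-diene with the second-generation Grubbs catalyst would give methyl (3S)-2-hydroxy-3-(triethylsilyloxy)cyclohex-4-ene-1-carboxylate F3, which holds no skipped diene. Mesylation (MsCl, Et3N, CH2Cl2, 0 °C) would give methyl (3S)-2-(methylsulfonyloxy)-3-(triethylsilyloxy)cyclohex-4-ene-1-carboxylate F4, and E1cB elimination with DBU toward the only acidic hydrogen, that on C1, would deliver 10.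

**Further compounds**

F1 | step 9 | methyl 5-O-[(2E)-3-methylpent-2-enoyl]shikimate | O[C@@H]1C=C(C(=O)OC)C[C@@H](OC(=O)/C=C(\C)CC)[C@@H]1O
F2 | step 5 | methyl (4S)-3-hydroxy-2-(prop-2-enyl)-4-(triethylsilyloxy)hex-5-enoate (mixture at C2 and C3) | COC(=O)C(CC=C)C(O)[C@@H](O[Si](CC)(CC)CC)C=C
F3 | step 5 | methyl (3S)-2-hydroxy-3-(triethylsilyloxy)cyclohex-4-ene-1-carboxylate (mixture at C1 and C2) | COC(=O)C1C(O)[C@@H](O[Si](CC)(CC)CC)C=CC1
F4 | step 5 | methyl (3S)-2-(methylsulfonyloxy)-3-(triethylsilyloxy)cyclohex-4-ene-1-carboxylate (mixture at C1 and C2) | COC(=O)C1C(OS(C)(=O)=O)[C@@H](O[Si](CC)(CC)CC)C=CC1
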